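**Retrosynthetic overview**
- Target ⇐ removal of four MOM groups from the protected flavonol; ring C is the only ring built, closed last by Algar–Flynn–Oyamada oxidation of a 2'-hydroxychalcone.
- Chalcone ⇐ Claisen–Schmidt (crossed aldol) condensation of a ring A methyl ketone with a ring B aldehyde; this is the key C–C bond.
- Ring A ketone ⇐ phloroacetophenone: 4-O-prenyl ether, then a chelation-directed aromatic Claisen rearrangement places the 1,1-dimethylallyl group between the two oxygens.
- Ring B aldehyde ⇐ 3,4-dihydroxybenzaldehyde: 4-O-allyl ether, Claisen rearrangement to C5, then cross-metathesis turns allyl into prenyl.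

Assumption: the target has no stereocentre and no stereogenic double bond, so it is achiral and no asymmetric step is needed.

**Ring A ketone**

Step 1
Reactants: 1 2,4,6-trihydroxyacetophenone (anhydrous)
Product: 2 1-[2,6-dihydroxy-4-(3-methylbut-2-en-1-yloxy)phenyl]ethan-1-one
Conditions: prenyl bromide (1.0 equiv), K2CO3 (1.05 equiv), acetone, 56 °C, 6 h
Reagents that add atoms: prenyl bromide (1-bromo-3-methylbut-2-ene), CC(C)=CCBr
Why: Williamson etherification: the 4-OH is the only hydroxyl not hydrogen-bonded to the acetyl group and the most acidic one, so one equivalent of the allylic bromide with a weak base gives mainly the 4-O-monoether (di-O- and C-prenylated by-products are removed by chromatography).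

Step 2
Reactants: 2 1-[2,6-dihydroxy-4-(3-methylbut-2-en-1-yloxy)phenyl]ethan-1-one
Product: 3 1-[2-hydroxy-6-(methoxymethoxy)-4-(3-methylbut-2-en-1-yloxy)phenyl]ethan-1-one
Conditions: MOMCl (1.1 equiv), DIPEA (1.5 equiv), CH2Cl2, 0 °C → rt
Reagents that add atoms: chloromethyl methyl ether (MOMCl), COCCl
Why: MOM protection (O-alkylation with an α-chloro ether): the two hydroxyls are equivalent and only one can chelate the carbonyl at a time, so one is alkylated and the other, now permanently chelated, stays free.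

Step 3
Reactants: 3 1-[2-hydroxy-6-(methoxymethoxy)-4-(3-methylbut-2-en-1-yloxy)phenyl]ethan-1-one
Product: 5 1-[2,4-dihydroxy-6-(methoxymethoxy)-3-(2-methylbut-3-en-2-yl)phenyl]ethan-1-one, via ortho-dienone 4 (not isolated)
Conditions: N,N-diethylaniline, 190 °C, sealed tube, Ar, 2–3 h
Reagents that add atoms: none
Why: Aromatic Claisen rearrangement ([3,3]-sigmatropic) with allylic transposition turns the O-prenyl group into a C-bound 1,1-dimethylallyl group; chelation of the 2-OH to the acetyl group fixes double-bond character in C3–C4 and C3 has the smaller neighbour (OH rather than OMOM), the para position is blocked by the acetyl group so no Cope migration follows, and the stereocentre of dienone 4 is lost on enolisation.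

Step 4
Reactants: 5 1-[2,4-dihydroxy-6-(methoxymethoxy)-3-(2-methylbut-3-en-2-yl)phenyl]ethan-1-one
Product: 6 1-[2-hydroxy-4,6-bis(methoxymethoxy)-3-(2-methylbut-3-en-2-yl)phenyl]ethan-1-one
Conditions: MOMCl (1.3 equiv), DIPEA (2 equiv), CH2Cl2, 0 → 40 °C
Reagents that add atoms: chloromethyl methyl ether (MOMCl), COCCl
Why: MOM protection: the non-chelated 4-OH is alkylated, while the 2-OH, chelated to the ketone and flanked by the tert-alkyl group, does not react under amine-base conditions.

**Ring B aldehyde**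

Step 5
Reactants: 7 3,4-dihydroxybenzaldehyde
Product: 8 3-hydroxy-4-(prop-2-en-1-yloxy)benzaldehyde
Conditions: allyl bromide (1.05 equiv), NaHCO3 (1.5 equiv), DMF, 40 °C, 20 h
Reagents that add atoms: allyl bromide (3-bromoprop-1-ene), C=CCBr
Why: Williamson etherification: the 4-OH para to the formyl group is clearly more acidic than the 3-OH, so NaHCO3 ionises and allylates it selectively.

Step 6
Reactants: 8 3-hydroxy-4-(prop-2-en-1-yloxy)benzaldehyde
Product: 10 3,4-dihydroxy-5-(prop-2-en-1-yl)benzaldehyde, via ortho-dienone 9 (not isolated)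
Conditions: neat, 190 °C, Ar, 2 h
Reagents that add atoms: none
Why: Aromatic Claisen rearrangement: only the ortho position C5 carries hydrogen (C3 bears the OH and the para position the formyl group), so the allyl group ends up at C5 and dienone 9 enolises to the catechol with loss of its stereocentre.

Step 7
Reactants: 10 3,4-dihydroxy-5-(prop-2-en-1-yl)benzaldehyde
Product: 11 3,4-bis(methoxymethoxy)-5-(prop-2-en-1-yl)benzaldehyde
Conditions: MOMCl (3 equiv), DIPEA (4 equiv), CH2Cl2, 0 °C → rt, 12 h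
Reagents that add atoms: chloromethyl methyl ether (MOMCl), COCCl
Why: MOM protection of both catechol hydroxyls with excess reagent; the aldehyde and the allyl group are inert.

Step 8
Reactants: 11 3,4-bis(methoxymethoxy)-5-(prop-2-en-1-yl)benzaldehyde
Product: 12 3,4-bis(methoxymethoxy)-5-(3-methylbut-2-en-1-yl)benzaldehyde
Conditions: 2-methyl-2-butene (large excess, co-solvent), second-generation Grubbs catalyst [RuCl2(=CHPh)(PCy3)(H2IMes)] (3 mol %), CH2Cl2, 40 °C, 12 h
Reagents that add atoms: 2-methyl-2-butene, CC=C(C)C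
Why: Olefin cross-metathesis: the terminal allyl alkene exchanges its CH2 end for the isopropylidene end of 2-methyl-2-butene with loss of volatile propene, and the ruthenium carbene tolerates the aldehyde and the acetals.

**Union and end game**

Step 9
Reactants: 6 1-[2-hydroxy-4,6-bis(methoxymethoxy)-3-(2-methylbut-3-en-2-yl)phenyl]ethan-1-one; 12 3,4-bis(methoxymethoxy)-5-(3-methylbut-2-en-1-yl)benzaldehyde
Product: 14 (2E)-3-[3,4-bis(methoxymethoxy)-5-(3-methylbut-2-en-1-yl)phenyl]-1-[2-hydroxy-4,6-bis(methoxymethoxy)-3-(2-methylbut-3-en-2-yl)phenyl]prop-2-en-1-one, via aldol adduct 13 (not isolated)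
Conditions: KOH (50% aq, 10 equiv), EtOH, 0 °C → rt, 48 h; aq NH4Cl work-up
Reagents that add atoms: none
Why: Claisen–Schmidt condensation (crossed aldol, then E1cB dehydration): only the methyl ketone can enolise and only the aldehyde is a good acceptor, the carbinol stereocentre of 13 is removed on dehydration, and the conjugated E-alkene forms under thermodynamic control while MOM ethers and alkenes are stable to hydroxide.

Step 10
Reactants: 14 the (E)-chalcone from step 9
Product: 16 2-[3,4-bis(methoxymethoxy)-5-(3-methylbut-2-en-1-yl)phenyl]-3-hydroxy-5,7-bis(methoxymethoxy)-8-(2-methylbut-3-en-2-yl)-4H-chromen-4-one, via trans-dihydroflavonol 15 (not isolated)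
Conditions: H2O2 (30% aq, 6 equiv), NaOH (2 M aq, 6 equiv), MeOH/THF, 0 °C → rt, 16 h; aq NH4Cl work-up
Reagents that add atoms: hydrogen peroxide, OO
Why: Algar–Flynn–Oyamada oxidative cyclisation: the only free phenoxide (2'-O, next to the dimethylallyl group) closes ring C at the β-carbon with α-hydroxylation by hydroperoxide to give 15, whose two stereocentres are erased on further oxidation to the flavonol, and alkaline H2O2 does not epoxidise the isolated electron-rich alkenes.

Step 11
Reactants: 16 the tetra-MOM flavonol from step 10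
Product: 17 2-[3,4-dihydroxy-5-(3-methylbut-2-en-1-yl)phenyl]-3,5,7-trihydroxy-8-(2-methylbut-3-en-2-yl)-4H-chromen-4-one
Conditions: HCl (1.25 M in MeOH, 10 equiv), MeOH/THF, 40 °C, about 3 h, Ar
Reagents that add atoms: none
Why: Acid-catalysed acetal methanolysis (MOM removal): the four aryl MOM acetals cleave under mild conditions at which protonation of the prenyl and dimethylallyl alkenes (chroman or dihydrofuran formation) is still slow, so the reaction is stopped as soon as the last MOM group is gone.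

**Compound list**

1 | 2,4,6-trihydroxyacetophenone | CC(=O)c1c(O)cc(O)cc1O | starting material
2 | 1-[2,6-dihydroxy-4-(3-methylbut-2-en-1-yloxy)phenyl]ethan-1-one | CC(=O)c1c(O)cc(OCC=C(C)C)cc1O | intermediate
3 | 1-[2-hydroxy-6-(methoxymethoxy)-4-(3-methylbut-2-en-1-yloxy)phenyl]ethan-1-one | CC(=O)c1c(O)cc(OCC=C(C)C)cc1OCOC | intermediate
4 | 4-acetyl-5-hydroxy-3-(methoxymethoxy)-6-(2-methylbut-3-en-2-yl)cyclohexa-2,4-dien-1-one (racemic, not isolated) | CC(=O)C1=C(O)C(C(C)(C)C=C)C(=O)C=C1OCOC | intermediate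
5 | 1-[2,4-dihydroxy-6-(methoxymethoxy)-3-(2-methylbut-3-en-2-yl)phenyl]ethan-1-one | CC(=O)c1c(O)c(C(C)(C)C=C)c(O)cc1OCOC | intermediate
6 | 1-[2-hydroxy-4,6-bis(methoxymethoxy)-3-(2-methylbut-3-en-2-yl)phenyl]ethan-1-one | CC(=O)c1c(O)c(C(C)(C)C=C)c(OCOC)cc1OCOC | intermediate
7 | 3,4-dihydroxybenzaldehyde | O=Cc1ccc(O)c(O)c1 | starting material
8 | 3-hydroxy-4-(prop-2-en-1-yloxy)benzaldehyde | O=Cc1ccc(OCC=C)c(O)c1 | intermediate
9 | 5-hydroxy-4-oxo-3-(prop-2-en-1-yl)cyclohexa-1,5-diene-1-carbaldehyde (racemic, not isolated) | O=CC1=CC(CC=C)C(=O)C(O)=C1 | intermediate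
10 | 3,4-dihydroxy-5-(prop-2-en-1-yl)benzaldehyde | O=Cc1cc(O)c(O)c(CC=C)c1 | intermediate
11 | 3,4-bis(methoxymethoxy)-5-(prop-2-en-1-yl)benzaldehyde | O=Cc1cc(OCOC)c(OCOC)c(CC=C)c1 | intermediate
12 | 3,4-bis(methoxymethoxy)-5-(3-methylbut-2-en-1-yl)benzaldehyde | O=Cc1cc(OCOC)c(OCOC)c(CC=C(C)C)c1 | intermediate
13 | 3-[3,4-bis(methoxymethoxy)-5-(3-methylbut-2-en-1-yl)phenyl]-3-hydroxy-1-[2-hydroxy-4,6-bis(methoxymethoxy)-3-(2-methylbut-3-en-2-yl)phenyl]propan-1-one (racemic, not isolated) | C=CC(C)(C)c1c(O)c(C(=O)CC(O)c2cc(OCOC)c(OCOC)c(CC=C(C)C)c2)c(OCOC)cc1OCOC | intermediate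
14 | (2E)-3-[3,4-bis(methoxymethoxy)-5-(3-methylbut-2-en-1-yl)phenyl]-1-[2-hydroxy-4,6-bis(methoxymethoxy)-3-(2-methylbut-3-en-2-yl)phenyl]prop-2-en-1-one | C=CC(C)(C)c1c(O)c(C(=O)/C=C/c2cc(OCOC)c(OCOC)c(CC=C(C)C)c2)c(OCOC)cc1OCOC | intermediate
15 | (2R*,3R*)-2-[3,4-bis(methoxymethoxy)-5-(3-methylbut-2-en-1-yl)phenyl]-3-hydroxy-5,7-bis(methoxymethoxy)-8-(2-methylbut-3-en-2-yl)-2,3-dihydro-4H-chromen-4-one (racemic trans, one enantiomer drawn, not isolated) | COCOc1cc(cc(CC=C(C)C)c1OCOC)[C@@H]1[C@@H](O)C(=O)c2c(OCOC)cc(OCOC)c(C(C)(C)C=C)c2O1 | intermediate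
16 | 2-[3,4-bis(methoxymethoxy)-5-(3-methylbut-2-en-1-yl)phenyl]-3-hydroxy-5,7-bis(methoxymethoxy)-8-(2-methylbut-3-en-2-yl)-4H-chromen-4-one | C=CC(C)(C)c1c(OCOC)cc(OCOC)c2c(=O)c(O)c(-c3cc(OCOC)c(OCOC)c(CC=C(C)C)c3)oc12 | intermediate
17 | 2-[3,4-dihydroxy-5-(3-methylbut-2-en-1-yl)phenyl]-3,5,7-trihydroxy-8-(2-methylbut-3-en-2-yl)-4H-chromen-4-one | C=CC(C)(C)c1c(O)cc(O)c2c(=O)c(O)c(-c3cc(O)c(O)c(CC=C(C)C)c3)oc12 | target

**Totals**
Total step count: 11. Longest linear sequence: 7 steps (steps 1–4, 9, 10, 11; the aldehyde branch, steps 5–8, 9, 10, 11, is equally long).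

**Three steps most likely to fail**

Step 3 (Claisen rearrangement on ring A). Risks are attack at C5 instead of C3 and thermal follow-up reactions of the free 4-OH with the new alkene. The fallback sets out from 2 and comes back at 6. The C2-symmetric diol 2 is itself heated in N,N-diethylaniline at 180 °C; its two ortho positions are equivalent, so the rearrangement can only give the triol 1-[2,4,6-trihydroxy-3-(2-methylbut-3-en-2-yl)phenyl]ethan-1-one F1. MOMCl (2.1 equiv) with DIPEA in CH2Cl2 then protects the 4-OH and the unhindered 6-OH. The 2-OH, pressed against the carbonyl by the tert-alkyl group, stays free, which gives 6. Regiochemistry is then set by symmetry and steric control of protection instead of by chelation control of the rearrangement.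

Step 10 (Algar–Flynn–Oyamada). A 6'-alkoxy group and a hindered 2'-phenoxide favour aurone formation. The fallback sets out from 14 and comes back at 16. Chalcone 14 is first closed without oxidant (NaOAc, EtOH/H2O, 80 °C) to the racemic flavanone F2. DDQ in dioxane at 100 °C dehydrogenates it to the flavone F3. LDA in THF at −78 °C lithiates C3, and B(OMe)3 traps the anion as the C3 dimethyl boronate F4. NaBO3·4H2O in THF/H2O at rt oxidises the C–B bond to the 3-hydroxyl, giving 16 without touching the alkenes.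

Step 11 (global MOM removal). Acid may cyclise the prenyl group onto the 4'-OH or the dimethylallyl group onto the 7-OH. The fallback sets out from 16 and comes back at 17. TMSOTf with 2,2'-bipyridyl in CH2Cl2 (0 °C → rt) exchanges the four aryl MOM ethers for trimethylsilyl ethers and silylates the 3-OH, giving the pentakis(trimethylsilyl) ether F5. Stirring F5 with water in THF at rt hydrolyses the silyl ethers to 17, so no Brønsted acid meets the alkenes.

**Further compounds**

F1 | step 3 | 1-[2,4,6-trihydroxy-3-(2-methylbut-3-en-2-yl)phenyl]ethan-1-one | CC(=O)c1c(O)cc(O)c(C(C)(C)C=C)c1O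
F2 | step 10 | 2-[3,4-bis(methoxymethoxy)-5-(3-methylbut-2-en-1-yl)phenyl]-5,7-bis(methoxymethoxy)-8-(2-methylbut-3-en-2-yl)-2,3-dihydro-4H-chromen-4-one (racemic) | C=CC(C)(C)c1c(OCOC)cc(OCOC)c2C(=O)CC(c3cc(OCOC)c(OCOC)c(CC=C(C)C)c3)Oc12
F3 | step 10 | 2-[3,4-bis(methoxymethoxy)-5-(3-methylbut-2-en-1-yl)phenyl]-5,7-bis(methoxymethoxy)-8-(2-methylbut-3-en-2-yl)-4H-chromen-4-one | C=CC(C)(C)c1c(OCOC)cc(OCOC)c2c(=O)cc(-c3cc(OCOC)c(OCOC)c(CC=C(C)C)c3)oc12
F4 | step 10 | dimethyl {2-[3,4-bis(methoxymethoxy)-5-(3-methylbut-2-en-1-yl)phenyl]-5,7-bis(methoxymethoxy)-8-(2-methylbut-3-en-2-yl)-4-oxo-4H-chromen-3-yl}boronate | C=CC(C)(C)c1c(OCOC)cc(OCOC)c2c(=O)c(B(OC)OC)c(-c3cc(OCOC)c(OCOC)c(CC=C(C)C)c3)oc12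
F5 | step 11 | 2-[3,4-bis(trimethylsilyloxy)-5-(3-methylbut-2-en-1-yl)phenyl]-8-(2-methylbut-3-en-2-yl)-3,5,7-tris(trimethylsilyloxy)-4H-chromen-4-one | C=CC(C)(C)c1c(O[Si](C)(C)C)cc(O[Si](C)(C)C)c2c(=O)c(O[Si](C)(C)C)c(-c3cc(O[Si](C)(C)C)c(O[Si](C)(C)C)c(CC=C(C)C)c3)oc12
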